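(The numbers come from no measurement; the result is computed.)

In the early hours of a run Jd is made from Ja and Jb and starts to be lost at once, so I asked how much of it each set-up still holds at the end.

| setting | oak | maple | larch | birch |
|---|---|---|---|---|
| Ja | 11 mM | 11 mM | 11 mM (fed, over 10.0 h) | 11 mM |
| Jb | 3.00 equiv (fed, over 10.0 h) | 3.00 equiv | 3.00 equiv | 3.00 equiv |
| time | 10 h | 10 h | 10 h |  |
| remark | a stirred flask in which Jb is dosed at a steady rate over 10.0 h without added volume, worked up at 10 h | everything together in a closed stirred flask, run for 10 h | all but Ja at the start; Ja goes in evenly over 10.0 h, the run ends at 10 h | a single well-mixed tank run continuously and read at steady state, 10 h in it on average |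

    2 Jb → Jh (k1 = 0.65 /M/h)
    Jb + Je → Jf + Jc (k2 = 7.2 /M/h)
    Ja + Jb → Jd + Jc (k3 = 30 /M/h)
    Jb + Jd → Je + Jc (k4 = 12 /M/h)
    Ja + Jd → Jj (k5 = 110 /M/h)
    Jb + Jf → Jg + Jc (k6 = 20 /M/h)

* the set-up with the highest amount of Jd at the outlet or at the end, in percent of the Ja put in ("none" if the first two lie within 2 percentage points) (oak / maple / larch / birch / none)
* amount of Jd at the outlet or at the end, in percent of the Ja put in, oak
* amount of Jd at the outlet or at the end, in percent of the Ja put in, maple
* amount of Jd at the outlet or at the end, in percent of the Ja put in, larch
* amount of Jd at the outlet or at the end, in percent of the Ja put in, birch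

- percentages count the Ja that a species holds: one Jj counts as two
- a step written with two of one species runs at k times the square of its concentration and takes two of it each time
- the stated concentrations are those of everything mixed, before any reaction; amounts are the same in each set-up
- the feed brings no volume worth counting
- run time (oak): 10 h

Jd leaves by two ways, with Ja to Jj and with Jb to Je. I took it as settled between making and losing (a quasi-steady state) and looked at how its losses divide. Let a and b be Ja and Jb as fractions of their charges. The split, the loss to Ja over the loss to Jb, is then N times a over b, where N is the ratio of the two constants divided by the equivalents: 3.06.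

Maple starts at that value. A dosed charge stands where its feed meets the reaction of Ja with Jb, and that is set by 3.30, the Ja charge times that constant times the dosing time. So oak, with Jb near 30.3% of its charge, has a split of 10.1. Larch, with Ja near 10.1% of its charge, has 0.309, and birch has 0.280.

With Jb held at its charge, the settled Jd is 19.3% for larch and, with the outflow as a further loss, 15.0% for birch. Birch's split is lower than larch's, yet its Jd came out lower, so one number was not enough. Nor did it order oak and maple: in maple Jd has a half-life of 1.8 h by the Jb way alone, with Jb as charged, shorter than the run. I put larch first.

The forecast chose larch, with 10.5% for oak, 7.1% for maple, 17.4% for larch and 14.1% for birch, in the words “Larch is best, more than 2 points ahead of birch”.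

The simulation gave larch first: oak 10.6%, maple 7.47%, larch 17.5%, birch 14.2%. Larch had not come to rest, with 15% of its Ja and 39% of its Jb still free, so its split read 1.16. A flask like oak with 27 mM of Ja has an early split of 24.8, and it ended with 80.0% in Jj and 1.91% in Jd. Left until 100 h, larch fell to 0.855% Jd while Jg rose from 7.50% to 39.6%.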